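## The problem

Gardenin E 15 is 5,3',5'-trihydroxy-6,7,8,4'-tetramethoxyflavone, a 2-aryl-4H-chromen-4-one in which benzo ring A is fused to pyranone ring C through C4a and C8a and ring B is attached to C2 by one aryl–vinyl bond. There is no stereocentre, so the whole difficulty is to place eight oxygen atoms and tell them apart: methyl ethers at O6, O7, O8 and O4', free hydroxyls at O5, O3' and O5'. Ring A is fully substituted, and in the customary flavone syntheses, where O1 is a phenolic oxygen from the start, this forces the preparation of a hexasubstituted ortho-hydroxy tetramethoxyphenyl ketone. The reagents are limited by the free phenols (easily oxidised and acylated), the pyranone (opened by strong aqueous base), the four methyl ethers that must stay when a fifth at O5 is removed, and ring A itself, whose para pair of oxygens at C5 and C8 invites oxidation to a quinone. Ring B is the easy part, because its pattern is already present in 3,5-dihydroxy-4-methoxybenzoic acid 6. The feature exploited here is C8a: in a 2,3,4,5-tetramethoxyphenyl ketone it is the only ring C–H, ortho to the acyl-bearing C4a and para to the C6 methoxy group. The enol oxygen of a 1,3-diketone built on that ketone can reach it through a six-membered array, whereas the enol carbon C3 cannot.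

## Retrosynthesis

**15 ⇒ 14 ⇒ 12 (O–acyl bonds at O3'/O5', then O5–CH3).** The last operations are protecting-group removals. The ring B phenols are carried as pivalates for three reasons:
- they make ring B electron-poor for the oxidative step;
- they are inert to the boron Lewis acid of the demethylation step;
- they keep the 4'-methoxy group from sitting between two free hydroxyls when a Lewis acid is present, where chelation could cleave it.

O5 is carried as a methyl ether. A free 5-hydroxyl in the diketone would close the pyranone in the classical sense and give a flavone without the C5 oxygen. A 5-methoxy group peri to the C4 carbonyl, by contrast, is the one methyl ether of a polymethoxyflavone that a chelating boron trihalide removes selectively. Methanolysis of 14 comes last because it is the mildest step and releases the free triphenol only at the end.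

**12 ⇒ 11 (O1–C8a).** Ring C is opened at the bond between the pyranone oxygen and ring A, leaving a C–H at C8a. The neighbouring cut, O1–C2 (cyclodehydration), would need a ring A ketone that already carries oxygen at C8a, that is, a hexasubstituted benzene. The chosen cut needs only the pentasubstituted ketone 5 and removes one ring and one C–O bond in a single step. The forward reaction is an anodic dehydrogenative C–O coupling. It must oxidise ring A and not ring B, and must substitute the C–H and not the methoxy-bearing ortho carbon.

**11 ⇒ 5 + 10 (C2–C3).** The 1,3-diketone is cut between the methylene carbon and the ring B carbonyl. The opposite cut (C3–C4) would need a ring A acid chloride and a ring B methyl ketone, both further from commercial materials, whereas 5 comes directly from a Friedel–Crafts acetylation. The forward reaction is a C-acylation under soft-enolisation conditions, which must leave the aryl pivalates of 10 untouched.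

**10 ⇒ 9 ⇒ 6 + 7 (acyl chloride, then two ester C–O bonds).** Ring B is bought with its oxygen pattern in place as 6. Exhaustive pivaloylation with three equivalents of 7 gives the mixed anhydride 8, whose hydrolysis in the same flask gives acid 9. Acid 9 is then converted to chloride 10. No carbon–carbon bond is made on this branch.

**5 ⇒ 4 ⇒ 3 ⇒ 1 (C4a–C4, O–CH3, C–O by Dakin).** The acetyl group is removed from the only type of free position of 1,2,3,4-tetramethoxybenzene 4; its two C–H positions are equivalent, so there is no regiochemical question. 4 comes from phenol 3 by methylation, and 3 from the cheap aldehyde 1 by Dakin oxidation through formate 2. The acetylation must be mild enough not to cleave the methoxy group that ends up ortho to the new ketone.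

## Roads not taken

**Alternative 1:** C4 is taken out as carbon monoxide, cutting C4a–C4 and C4–C3 at once. In the forward sense a zerovalent palladium catalyst such as Pd(dba)2 with a bisphosphine would join three components to give diketone A1. They are aryl iodide A2, which is 1,3-bis(benzyloxy)-2-iodo-4,5,6-trimethoxybenzene, CO, and the enolate of methyl ketone A3, which is 1-[3,5-bis(benzyloxy)-4-methoxyphenyl]ethan-1-one.
- Merits: carbonylative α-arylation of ketones is an established reaction class, and A3 is a simple ring B methyl ketone within easy reach of 6. Ring A of A1 is symmetric about the C4a–C7 axis, so after hydrogenolysis either ortho hydroxyl closes the pyranone and the other becomes the 5-OH. The target would follow in two operations with no demethylation and no regiochemical question. In precedent and in cleanness of the end game this road is better than the chosen one.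
- Weak points: A2 is itself a hexasubstituted benzene derived from an uncommon resorcinol and needs several steps. Oxidative addition and CO insertion at an iodide flanked by two benzyloxy groups on a very electron-rich ring are slow, so reduction of A2 or non-carbonylative arylation of A3 compete. Four benzyl groups are carried as ballast.
- Comparison: the chosen plan sets against it a ring A fragment 5 that is only pentasubstituted and reached in three steps from 1, no precious metal, and no prior oxygen or halogen at C8a. It pays with an unprecedented key step, for which a halogen-based fallback making the same bond is kept ready.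

**Alternative 2:** Ring A is grown on a preformed pyranone, with the last bond C4a–C5. Addition of the C6 carbanion of pyranone A7, which is 2-[3,5-bis(benzyloxy)-4-methoxyphenyl]-4H-pyran-4-one, to dimethyl squarate A6 would give cyclobutenone A5. On heating, A5 opens to a vinylketene that closes by 6π electrocyclisation onto the adjacent pyranone C–H and tautomerises to the 5,8-hydroquinone A4.
- Merits: the ring expansion is a reliable way to make heavily oxygenated hydroquinones. The 6- and 7-methoxy groups arrive with A6. The 5-hydroxyl is free at once and is told apart from O8 by its hydrogen bond to the carbonyl, so no demethylation is needed. Here too the alternative differentiates the oxygens more elegantly than the chosen plan.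
- Weak points: a carbanion at C6 of a 4-pyranone, itself a Michael acceptor, is awkward to generate. A7 must be built first. A4 is an air-sensitive para-hydroquinone, and the selective methylation of O8 and hydrogenolysis add steps.
- Comparison: the chosen plan is shorter, uses no organometallic pyranone, and never passes through a free hydroquinone. It accepts one selective demethylation (step 8) in return.

**Alternative 3:** Ring B is made last from two heterocycles, cutting C1'–C2' and C1'–C6'. The carbanion of the 2-methyl group of chromone A9, which is 5,6,7,8-tetramethoxy-2-methyl-4H-chromen-4-one, would add to C2 of pyranone A10, which is 3,5-bis(benzyloxy)-4H-pyran-4-one. Ring opening and intramolecular aldol condensation would give the 4'-phenol A8, to be methylated at O4' and then deprotected.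
- Merits: the 4'-oxygen emerges as the only free hydroxyl, so the methoxy-between-two-hydroxyls pattern of ring B is set without ambiguity, and the route is convergent.
- Weak points: A9 needs exactly the ortho-hydroxylated, hexasubstituted ring A ketone that is the classical bottleneck. A9 is also an electrophile at C2 toward its own anion. A10 must be prepared. The ring transformation on a 3,5-dialkoxypyranone is itself without close precedent, so the road carries novelty risk without saving steps.
- Comparison: in setting the ring B pattern the alternative is as good as the chosen plan, but the chosen plan obtains that pattern by purchase of 6 and spends its one risky step on ring A, where the real difficulty lies.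

Key step: step 7

Assumption: diketone 11 is drawn as the diketo tautomer; it is expected to exist mainly as the chelated enol, and both tautomers lead to the same cyclisation.

## Route

Step 1
Reactants: 1 2,3,4-trimethoxybenzaldehyde
Product: 3 2,3,4-trimethoxyphenol, via aryl formate 2 (not isolated)
Conditions: 30% aq. H2O2, cat. H2SO4, MeOH, rt
Reagents that add atoms: hydrogen peroxide, OO
Why: Acid-catalysed Dakin oxidation; the electron-rich aryl group with ortho and para methoxy donors migrates in the peroxide adduct, and the formate 2 is methanolysed in the same flask to the phenol.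

Step 2
Reactants: 3 2,3,4-trimethoxyphenol
Product: 4 1,2,3,4-tetramethoxybenzene
Conditions: MeI, K2CO3, acetone, reflux
Reagents that add atoms: iodomethane, CI
Why: Williamson O-methylation of a phenol; there is no competing nucleophilic site.

Step 3
Reactants: 4 1,2,3,4-tetramethoxybenzene
Product: 5 1-(2,3,4,5-tetramethoxyphenyl)ethan-1-one
Conditions: AcOH, (CF3CO)2O, cat. 85% H3PO4, CH2Cl2, 0 °C to rt
Reagents that add atoms: acetic acid, CC(=O)O
Why: Friedel–Crafts acetylation through acetyl trifluoroacetate made in the flask; the two free positions of 4 are equivalent and each is ortho and para to methoxy groups, and the absence of a chelating metal halide should spare the methoxy group ortho to the new ketone.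

Step 4
Reactants: 6 3,5-dihydroxy-4-methoxybenzoic acid; 7 pivaloyl chloride
Product: 9 4-methoxy-3,5-bis(pivaloyloxy)benzoic acid, via mixed anhydride 8 (not isolated)
Conditions: 7 (3.3 equiv), pyridine, cat. DMAP, CH2Cl2, 0 °C to rt; then H2O, rt
Reagents that add atoms: pivaloyl chloride (second equivalent), CC(C)(C)C(Cl)=O; pivaloyl chloride (third equivalent for 8 only), CC(C)(C)C(Cl)=O; water, O
Why: DMAP-catalysed O-acylation that consumes three equivalents of 7: two give the aryl pivalates and the third turns the carboxylic acid into the mixed anhydride 8. Added water then cleaves only the anhydride, either mode of attack giving acid 9 and pivalic acid, while the hindered aryl pivalates survive.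

Step 5
Reactants: 9 4-methoxy-3,5-bis(pivaloyloxy)benzoic acid
Product: 10 4-methoxy-3,5-bis(pivaloyloxy)benzoyl chloride
Conditions: (COCl)2, cat. DMF, CH2Cl2, 0 °C to rt
Reagents that add atoms: oxalyl chloride, O=C(Cl)C(Cl)=O
Why: Standard acid chloride formation through the chloroiminium catalyst; the by-products are gases and the esters are inert, so the crude chloride can be used directly.

Step 6
Reactants: 5 1-(2,3,4,5-tetramethoxyphenyl)ethan-1-one; 10 4-methoxy-3,5-bis(pivaloyloxy)benzoyl chloride
Product: 11 1-[4-methoxy-3,5-bis(pivaloyloxy)phenyl]-3-(2,3,4,5-tetramethoxyphenyl)propane-1,3-dione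
Conditions: MgBr2·OEt2, i-Pr2NEt, CH2Cl2, rt; then 1 M HCl
Reagents that add atoms: none
Why: Claisen-type C-acylation by soft enolisation; the magnesium-chelated enolate of the ortho-methoxy ketone forms with an amine base and attacks the acid chloride far faster than the hindered aryl pivalates, and the diketone is held as its magnesium chelate against a second acylation.

Step 7
Reactants: 11 1-[4-methoxy-3,5-bis(pivaloyloxy)phenyl]-3-(2,3,4,5-tetramethoxyphenyl)propane-1,3-dione
Product: 12 5,6,7,8,4'-pentamethoxy-3',5'-bis(pivaloyloxy)flavone
Conditions: graphite anode, Pt cathode, undivided cell, constant current, 2.2 F mol−1, Bu4NPF6, dry HFIP/CH2Cl2 (4:1), rt, argon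
Reagents that add atoms: none
Why: Proposed new method: anodic removal of one electron from 11 should give the radical cation of the tetramethoxyaryl ketone (ring A), and in the open, non-chelated rotamer of the enol, which the hydrogen-bond-donating HFIP favours, the oxygen on C2 lies over the ring carbon that carries the only ring hydrogen; attack there, loss of the enol proton to the hexafluoroisopropoxide made at the cathode, a second electron transfer and loss of the ring proton give the aromatic pyranone, while H2 leaves at the cathode. Should the enol be oxidised first, the oxygen terminus of the 1,3-dicarbonyl radical can add to the same carbon and the sequence ends in the same product, so both oxidation sites converge. The closest known reaction types are anodic dehydrogenative C(sp2)–H/O–H cyclisations through arene radical cations or heteroatom radicals, namely biaryl-2-carboxylic acids to benzocoumarins and anilides to benzoxazoles; an enol oxygen of a 1,3-diketone has not been shown in this role. Ring C closes as a six-membered ring through oxygen onto an aromatic carbon (6-exo with respect to the C8–C8a π bond), and C3 could only close a four-membered ring, so carbon cyclisation is excluded; no stereocentre is formed. Three selectivities are needed. Ring A must be oxidised before ring B, which the four methoxy donors on ring A and the two electron-poor pivalates plus the acyl group on ring B should secure. Substitution at C–H must win over ipso attack at the methoxy-bearing ortho carbon: the C–H adduct is drained irreversibly by oxidation and proton loss, whereas the ipso adduct has no proton to lose and can revert, and the dry, acid-free medium disfavours its collapse by loss of methanol. The electrolysis must stop after two electrons, which the charge limit and the electron-poor pyranone now conjugated to ring A in 12 should allow.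

Step 8
Reactants: 12 5,6,7,8,4'-pentamethoxy-3',5'-bis(pivaloyloxy)flavone
Product: 14 5-hydroxy-6,7,8,4'-tetramethoxy-3',5'-bis(pivaloyloxy)flavone, via dichloroboryl ether 13 (not isolated)
Conditions: BCl3 (2 equiv), CH2Cl2, −78 to 0 °C; then H2O
Reagents that add atoms: boron trichloride (its atoms stay in 13 only), ClB(Cl)Cl
Why: Chelation-controlled ether cleavage; BCl3 bridges the C4 carbonyl and the peri 5-methoxy oxygen, chloride removes that methyl group, and water frees the hydrogen-bonded 5-hydroxyl. The other methoxy groups lack such a chelate, and the pivalates both resist BCl3 and keep the 4'-methoxy group from being flanked by free hydroxyls.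

Step 9
Reactants: 14 5-hydroxy-6,7,8,4'-tetramethoxy-3',5'-bis(pivaloyloxy)flavone
Product: 15 Gardenin E (5,3',5'-trihydroxy-6,7,8,4'-tetramethoxyflavone)
Conditions: K2CO3, MeOH, rt, argon; then 1 M HCl
Reagents that add atoms: none
Why: Base-mediated transesterification of aryl esters; phenoxides are good leaving groups, so the pivalates should leave at room temperature under conditions that do not open the pyranone or touch the methyl ethers.

## Compound list

1 | 2,3,4-trimethoxybenzaldehyde | COc1ccc(C=O)c(OC)c1OC | starting material
2 | 2,3,4-trimethoxyphenyl formate | COc1ccc(OC=O)c(OC)c1OC | intermediate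
3 | 2,3,4-trimethoxyphenol | COc1ccc(O)c(OC)c1OC | intermediate
4 | 1,2,3,4-tetramethoxybenzene | COc1ccc(OC)c(OC)c1OC | intermediate
5 | 1-(2,3,4,5-tetramethoxyphenyl)ethan-1-one | CC(=O)c1cc(OC)c(OC)c(OC)c1OC | intermediate
6 | 3,5-dihydroxy-4-methoxybenzoic acid | COc1c(O)cc(C(=O)O)cc1O | starting material
7 | pivaloyl chloride (2,2-dimethylpropanoyl chloride) | CC(C)(C)C(Cl)=O | starting material
8 | 4-methoxy-3,5-bis(pivaloyloxy)benzoic pivalic anhydride | COc1c(OC(=O)C(C)(C)C)cc(C(=O)OC(=O)C(C)(C)C)cc1OC(=O)C(C)(C)C | intermediate
9 | 4-methoxy-3,5-bis(pivaloyloxy)benzoic acid | COc1c(OC(=O)C(C)(C)C)cc(C(=O)O)cc1OC(=O)C(C)(C)C | intermediate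
10 | 4-methoxy-3,5-bis(pivaloyloxy)benzoyl chloride | COc1c(OC(=O)C(C)(C)C)cc(C(=O)Cl)cc1OC(=O)C(C)(C)C | intermediate
11 | 1-[4-methoxy-3,5-bis(pivaloyloxy)phenyl]-3-(2,3,4,5-tetramethoxyphenyl)propane-1,3-dione | COc1cc(C(=O)CC(=O)c2cc(OC(=O)C(C)(C)C)c(OC)c(OC(=O)C(C)(C)C)c2)c(OC)c(OC)c1OC | intermediate
12 | 5,6,7,8,4'-pentamethoxy-3',5'-bis(pivaloyloxy)flavone | COc1c(OC(=O)C(C)(C)C)cc(-c2cc(=O)c3c(OC)c(OC)c(OC)c(OC)c3o2)cc1OC(=O)C(C)(C)C | intermediate
13 | 5-(dichloroboryloxy)-6,7,8,4'-tetramethoxy-3',5'-bis(pivaloyloxy)flavone | COc1c(OC(=O)C(C)(C)C)cc(-c2cc(=O)c3c(OB(Cl)Cl)c(OC)c(OC)c(OC)c3o2)cc1OC(=O)C(C)(C)C | intermediate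
14 | 5-hydroxy-6,7,8,4'-tetramethoxy-3',5'-bis(pivaloyloxy)flavone | COc1c(OC(=O)C(C)(C)C)cc(-c2cc(=O)c3c(O)c(OC)c(OC)c(OC)c3o2)cc1OC(=O)C(C)(C)C | intermediate
15 | Gardenin E (5,3',5'-trihydroxy-6,7,8,4'-tetramethoxyflavone) | COc1c(O)cc(-c2cc(=O)c3c(O)c(OC)c(OC)c(OC)c3o2)cc1O | target

## Step count and risks

Total: 9 steps. Longest linear sequence: 7 steps (steps 1, 2, 3, 6, 7, 8, 9; 1 → 3 → 4 → 5 → 11 → 12 → 14 → 15). Steps 4 and 5 form the two-step ring B branch that joins at step 6.

**Step 7 (key step, proposed new method).** Three processes are most likely to go wrong:
- ipso attack of the enol oxygen at the methoxy-bearing ortho carbon followed by loss of methanol or of a methyl group, because that carbon also carries positive charge in the ring A radical cation;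
- oxidation at the enol with carbon–carbon dimerisation at C3;
- further oxidation of ring A in the product with demethylation toward a quinone, because substrate and product are expected to oxidise at similar potentials.

Fallback by known chemistry, making the same O1–C8a bond from a halide: the fallback sets out from 5. Ring bromination with NBS in MeCN at the only ring C–H should give 1-(2-bromo-3,4,5,6-tetramethoxyphenyl)ethan-1-one F1. Acylation of F1 with 10 under the conditions of step 6 should give 1-(2-bromo-3,4,5,6-tetramethoxyphenyl)-3-[4-methoxy-3,5-bis(pivaloyloxy)phenyl]propane-1,3-dione F2. An intramolecular Ullmann-type O-arylation of the diketone enolate (CuI, 1,10-phenanthroline, K3PO4, toluene, 100 °C) then closes ring C and comes back to the route at 12.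

**Step 3.** The likely failure is loss of the methyl group ortho to the new ketone by acid-assisted, chelation-driven ether cleavage, or incomplete acylation if the mixed anhydride is too weak an electrophile for this ring. Fallback that makes the ortho-hydroxy ketone on purpose: set out from 3. Fries-type ortho C-acetylation with AcOH and BF3·OEt2 at 80 °C should give 1-(2-hydroxy-3,4,5-trimethoxyphenyl)ethan-1-one F3, and O-methylation of F3 (MeI, K2CO3, acetone) returns to the route at 5, bypassing 4.

**Step 6.** The likely failures are O-acylation of the enolate, a second acylation of the product, or acyl transfer from an aryl pivalate to the enolate, all consequences of running enolate and acylating agent together under base. Fallback with a preformed, neutral enol equivalent: set out from 5. Silylation (Me3SiOTf, Et3N, CH2Cl2, 0 °C) should give trimethyl{[1-(2,3,4,5-tetramethoxyphenyl)ethenyl]oxy}silane F4. C-acylation of F4 with 10 promoted by ZnCl2 in CH2Cl2/Et2O, with no amine present, returns to the route at 11.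

**Step 8.** The likely failure is continued Lewis-acid dealkylation after the first chelate has formed (loss of the 6-O-methyl group next to the boron-bound oxygen) or acyl cleavage of a pivalate by excess BCl3. Fallback that avoids a Lewis acid and reverses the order of the end game: set out from 12. Methanolysis (K2CO3, MeOH, rt) should give 3',5'-dihydroxy-5,6,7,8,4'-pentamethoxyflavone F5. Brønsted-acid hydrolysis of the peri 5-methoxy group of F5, which is a vinylogous ester position (conc. HCl, EtOH, reflux), should then lead directly to 15, with no chelating metal present to endanger the 4'-methoxy group.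

## Further compounds

F1 | step 7 | 1-(2-bromo-3,4,5,6-tetramethoxyphenyl)ethan-1-one | CC(=O)c1c(Br)c(OC)c(OC)c(OC)c1OC
F2 | step 7 | 1-(2-bromo-3,4,5,6-tetramethoxyphenyl)-3-[4-methoxy-3,5-bis(pivaloyloxy)phenyl]propane-1,3-dione | COc1c(OC(=O)C(C)(C)C)cc(C(=O)CC(=O)c2c(Br)c(OC)c(OC)c(OC)c2OC)cc1OC(=O)C(C)(C)C
F3 | step 3 | 1-(2-hydroxy-3,4,5-trimethoxyphenyl)ethan-1-one | CC(=O)c1cc(OC)c(OC)c(OC)c1O
F4 | step 6 | trimethyl{[1-(2,3,4,5-tetramethoxyphenyl)ethenyl]oxy}silane | C=C(O[Si](C)(C)C)c1cc(OC)c(OC)c(OC)c1OC
F5 | step 8 | 3',5'-dihydroxy-5,6,7,8,4'-pentamethoxyflavone | COc1c(O)cc(-c2cc(=O)c3c(OC)c(OC)c(OC)c(OC)c3o2)cc1O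
A1 | alternative 1 | 1-[2,6-bis(benzyloxy)-3,4,5-trimethoxyphenyl]-3-[3,5-bis(benzyloxy)-4-methoxyphenyl]propane-1,3-dione | COc1c(OCc2ccccc2)cc(C(=O)CC(=O)c2c(OCc3ccccc3)c(OC)c(OC)c(OC)c2OCc2ccccc2)cc1OCc1ccccc1
A2 | alternative 1 | 1,3-bis(benzyloxy)-2-iodo-4,5,6-trimethoxybenzene | COc1c(OC)c(OCc2ccccc2)c(I)c(OCc2ccccc2)c1OC
A3 | alternative 1 | 1-[3,5-bis(benzyloxy)-4-methoxyphenyl]ethan-1-one | COc1c(OCc2ccccc2)cc(C(C)=O)cc1OCc1ccccc1
A4 | alternative 2 | 3',5'-bis(benzyloxy)-5,8-dihydroxy-6,7,4'-trimethoxyflavone | COc1c(OCc2ccccc2)cc(-c2cc(=O)c3c(O)c(OC)c(OC)c(O)c3o2)cc1OCc1ccccc1
A5 | alternative 2 | 4-{6-[3,5-bis(benzyloxy)-4-methoxyphenyl]-4-oxo-4H-pyran-2-yl}-4-hydroxy-2,3-dimethoxycyclobut-2-en-1-one (racemic) | COC1=C(OC)C(O)(c2cc(=O)cc(-c3cc(OCc4ccccc4)c(OC)c(OCc4ccccc4)c3)o2)C1=O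
A6 | alternative 2 | dimethyl squarate (3,4-dimethoxycyclobut-3-ene-1,2-dione) | COC1=C(OC)C(=O)C1=O
A7 | alternative 2 | 2-[3,5-bis(benzyloxy)-4-methoxyphenyl]-4H-pyran-4-one | COc1c(OCc2ccccc2)cc(-c2cc(=O)cco2)cc1OCc1ccccc1
A8 | alternative 3 | 3',5'-bis(benzyloxy)-4'-hydroxy-5,6,7,8-tetramethoxyflavone | COc1c(OC)c(OC)c2oc(-c3cc(OCc4ccccc4)c(O)c(OCc4ccccc4)c3)cc(=O)c2c1OC
A9 | alternative 3 | 5,6,7,8-tetramethoxy-2-methyl-4H-chromen-4-one | Cc1cc(=O)c2c(OC)c(OC)c(OC)c(OC)c2o1
A10 | alternative 3 | 3,5-bis(benzyloxy)-4H-pyran-4-one | O=c1c(OCc2ccccc2)cocc1OCc1ccccc1
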